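Slowness first: how does the acid set free behave in a flask where the coupling of electrophile and nucleophile is quick but the free base comes late and takes acid up slowly?

electrophile 0.31 M; nucleophile 0.310 M; free base 0.310 M (fed, over 50 min); time 50 min; the fed solution adds 0.10 times the starting volume

    acid set free + free base ⇌ salt of the base (K1 = 52000 M⁻¹, k1 = 0.014 M⁻¹ s⁻¹)
    nucleophile + acid set free ⇌ protonated nucleophile, settled at all times (K2 = 54 M⁻¹)
    crystals ⇌ acid set free, rate k3*(cs3 - [acid set free]) while solid is left; crystals form when [acid set free] > cs3 (cs3 = 9.3 mM, k3 = 0.030 s⁻¹)
    electrophile + nucleophile → acid set free + product (k4 = 0.027 M⁻¹ s⁻¹)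
    nucleophile ⇌ dormant form (K5 = 29, k5 = 2.5 × 10⁻⁴ s⁻¹)

* part of the electrophile that has reacted at 50 min
* share of free nucleophile in free nucleophile and protonated nucleophile together, at 50 min

- acid set free is meant together with its crystals
- every charge counts on the volume at the start, and the solution that is fed holds the whole dose
- solid, in amounts per volume of the solution: crystals
- run time (flask): 50 min

**How fast does acid appear, and how fast does free base arrive?** The coupling starts at 0.156 M min⁻¹, while the feed delivers 0.00620 M min⁻¹, so acid is made much faster than free base comes.

**Once fed, does the free base take the acid at once?** No. With dissolved acid at its solubility, free base is used in a pseudo-first-order way, with a half-life of 88.7 min, longer than the run. The dose spends on average half of the dosing time in the flask, so I reckon on about 0.0605 M of salt.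

**The weak spot: are crystals sure to stand at the end?** They need roughly 22.5% of the electrophile reacted. The electrophile's half-life as charged is 1.4 min, short against 50 min, so I expect crystals.

**What does that do to the nucleophile?** Dissolved acid near 9.3 mM meets the protonation balance with constant 54 M⁻¹. Their product is ρ = 0.502, the protonation ratio: protonated nucleophile over free nucleophile while crystals stand. The free share is then 1/(1 + ρ), or 66.6%, however much nucleophile is left.

**And c?** The charges are equal, so the nucleophile charged allows c up to 100%. The dormant form also takes nucleophile, and my reckoning stops there.

The forecast gives c as 90% (85% to 94%) and fr as 68.6% (66% to 71%), with the crystals “holding dissolved acid near saturation”.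

The flask gives c = 90.2% and fr = 68.4%.

In this flask at 50 min, protonated over free reads 0.462 against ρ, with 0.193 M of crystals and 0.00857 M of dissolved acid. Taking away the saturation of acid set free lowers c from 90.2% to 83.1%, a change of 7.1 percentage points, so that saturation is one part of the conversion reached. The neighbour flask charged with 0.53 M of electrophile has the same ρ, which holds no electrophile charge, so I expect a free share of 66.6%. With 0.218 M of crystals there, it computes to 68.8%, while its c is 57.0%.

(The constants are assumed; the run is a simulation.)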